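**Retrosynthetic overview** (TBS = tert-butyldimethylsilyl)

- The route rests on one feature of the five-membered lactone ring (O1–C2–C3–C4–C5): C3 (methyl) and C4 (carboxyl) are the α and β carbons of the C2 carbonyl, so both substituents can be added across the C3=C4 alkene of a plain (R)-5-alkylbutenolide.
- Target 21 ← hydroxy acid 19 (acetylation) ← butenolide orthothioester 16 (C(SMe)3 as masked CO2H, silyl ether removed in the same operation).
- 16 ← saturated lactone 12 by restoring C3=C4 (α-selenenylation, selenoxide syn elimination).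
- 12 ← butenolide 8 + (MeS)3CLi + MeI: the C4–C(carboxyl) and C3–CH3 bonds are formed in one flask.
- 8 ← hydroxy ynoate 6 (semihydrogenation, then lactonisation closes the only ring) ← aldehyde 4 + methyl propiolate (asymmetric alkynylation sets C5) ← 1,14-tetradecanediol.

Key step: step 5

Assumption: the catalyst from Me2Zn and (S,S)-ProPhenol (2,6-bis{[(S)-2-(hydroxydiphenylmethyl)pyrrolidin-1-yl]methyl}-4-methylphenol) is taken to give the (R)-alkynol from this aliphatic aldehyde; if Mosher ester analysis of 6 should show the opposite sense, the (R,R)-ligand is used with no other change.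

**Step 1**
Reactants: 1 1,14-tetradecanediol
Product: 3 14-[(tert-butyldimethylsilyl)oxy]tetradecan-1-ol, via monosodium alkoxide 2 (not isolated)
Conditions: NaH (1.0 equiv), THF, 0 → 50 °C; TBSCl (1.0 equiv), rt
Reagents that add atoms: tert-butyldimethylsilyl chloride, CC(C)(C)[Si](C)(C)Cl
Why: Williamson-type O-silylation of the monosodium alkoxide, which precipitates from THF and is silylated faster than it exchanges to the dialkoxide, so the symmetric diol is monoprotected.

**Step 2**
Reactants: 3 14-[(tert-butyldimethylsilyl)oxy]tetradecan-1-ol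
Product: 4 14-[(tert-butyldimethylsilyl)oxy]tetradecanal
Conditions: TEMPO (10 mol %), PhI(OAc)2 (1.1 equiv), CH2Cl2, rt
Reagents that add atoms: none
Why: TEMPO-catalysed alcohol oxidation (oxoammonium cycle with PhI(OAc)2 as terminal oxidant) stops at the aldehyde under anhydrous conditions and leaves the silyl ether alone.

**Step 3**
Reactants: 4 14-[(tert-butyldimethylsilyl)oxy]tetradecanal; 5 methyl propiolate
Product: 6 methyl (R)-17-[(tert-butyldimethylsilyl)oxy]-4-hydroxyheptadec-2-ynoate
Conditions: Me2Zn (3 equiv), (S,S)-ProPhenol (20 mol %), Ph3P=O (40 mol %), toluene, 4 °C, slow addition of 4; aq. NH4Cl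
Reagents that add atoms: none
Why: Zinc–ProPhenol asymmetric alkynylation, in which the alkynylzinc made from methyl propiolate and Me2Zn is delivered to one face of the aldehyde inside the dinuclear zinc pocket of the chiral ligand, setting the carbinol centre (the later C5) as R, while slow addition of the aldehyde suppresses its self-aldol reaction.

**Step 4**
Reactants: 6 methyl (R)-17-[(tert-butyldimethylsilyl)oxy]-4-hydroxyheptadec-2-ynoate
Product: 8 (R)-5-[13-(tert-butyldimethylsilyloxy)tridecyl]furan-2(5H)-one, via Z-hydroxy enoate 7 (not isolated)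
Conditions: H2 (1 atm), Pd on CaCO3 poisoned with Pb(OAc)2, quinoline, EtOAc, rt; then PPTS (cat.), CH2Cl2, rt
Reagents that add atoms: none
Why: Lindlar-type syn semihydrogenation gives the Z-enoate 7, whose cis hydroxyl and ester close the five-membered lactone ring by intramolecular transesterification (5-exo-trig acyl substitution) under mild acid, and since the C–O bond at the stereocentre is not broken the R configuration is retained.

**Step 5**
Reactants: 8 (R)-5-[13-(tert-butyldimethylsilyloxy)tridecyl]furan-2(5H)-one; 9 tris(methylthio)methane; 10 iodomethane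
Product: 12 (3S,4S,5R)-5-[13-(tert-butyldimethylsilyloxy)tridecyl]-3-methyl-4-[tris(methylsulfanyl)methyl]oxolan-2-one, via lithium enolate 11 (not isolated)
Conditions: 9, n-BuLi, THF, −78 °C; add 8, −78 °C; MeI, DMPU, −78 → −30 °C; aq. NH4Cl
Reagents that add atoms: none
Why: Tris(methylthio)methane is lithiated to (MeS)3CLi, a soft, sulfur-stabilised and bulky carboxyl-anion equivalent that adds in Michael fashion to C4 of butenolide 8, forming the C4–C(carboxyl) bond, and the lithium enolate 11 so formed is C-methylated at C3 by iodomethane, forming the C3–CH3 bond. The closest known reaction type is the tandem conjugate addition–enolate alkylation (three-component coupling) of γ-alkyl butenolides with lithiated trithioorthoformates, as used for paraconic-type lactone acids. No ring is closed; the five-membered lactone ring is carried through intact. The C4 centre is controlled by the C5 side chain, the nucleophile entering the face anti to it (4,5-trans), and the C3 centre by the new C(SMe)3 group, iodomethane approaching the enolate anti to it (3,4-trans), so the (3S,4S,5R) isomer is expected. The step needs 1,4-addition to win over 1,2-addition and over γ-deprotonation at C5, which the softness and size of the carbanion and the temperature of −78 °C secure, and C5, set in step 3, is not touched. Both new centres are erased when the C3=C4 alkene is restored in step 7, so only the regiochemistry of the two bond formations has to be complete.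

**Step 6**
Reactants: 12 (3S,4S,5R)-5-[13-(tert-butyldimethylsilyloxy)tridecyl]-3-methyl-4-[tris(methylsulfanyl)methyl]oxolan-2-one
Product: 14 (3S,4S,5R)-5-[13-(tert-butyldimethylsilyloxy)tridecyl]-3-methyl-3-(phenylselanyl)-4-[tris(methylsulfanyl)methyl]oxolan-2-one, via lithium enolate 13 (not isolated)
Conditions: LiN(i-Pr)2 (1.2 equiv), THF, −78 °C; PhSeBr, THF, −78 °C
Reagents that add atoms: benzeneselenenyl bromide, Br[Se]c1ccccc1
Why: Kinetic deprotonation can only occur at C3, since the orthothioester carbon bears no hydrogen, and α-selenenylation of the lactone enolate at −78 °C (cold, so that the enolate does not revert by retro-Michael loss of the carbanion) puts selenium on the face anti to the C(SMe)3 group, that is cis to C4–H.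

**Step 7**
Reactants: 14 (3S,4S,5R)-5-[13-(tert-butyldimethylsilyloxy)tridecyl]-3-methyl-3-(phenylselanyl)-4-[tris(methylsulfanyl)methyl]oxolan-2-one
Product: 16 (R)-5-[13-(tert-butyldimethylsilyloxy)tridecyl]-3-methyl-4-[tris(methylsulfanyl)methyl]furan-2(5H)-one, via selenoxide 15 (not isolated)
Conditions: mCPBA (1.0 equiv), CH2Cl2, −78 °C; Et3N (2 equiv), −78 °C → rt
Reagents that add atoms: none
Why: One equivalent of peracid at −78 °C should oxidise selenium far faster than the hindered, electron-poor orthothioester sulfurs, and the selenoxide undergoes syn elimination through a five-membered transition state toward the cis C4–H to give the conjugated, tetrasubstituted ring alkene, with Et3N trapping PhSeOH and C5 not involved.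

**Step 8**
Reactants: 16 (R)-5-[13-(tert-butyldimethylsilyloxy)tridecyl]-3-methyl-4-[tris(methylsulfanyl)methyl]furan-2(5H)-one
Product: 19 (R)-2-(13-hydroxytridecyl)-4-methyl-5-oxo-2,5-dihydrofuran-3-carboxylic acid, via S-methyl thioester 17 (not isolated), via silyl-protected acid 18 (not isolated)
Conditions: HgO, BF3·OEt2, THF/H2O (4:1), 0 °C → rt; filter; then 48% aq. HF, MeCN, 0 °C → rt
Reagents that add atoms: water, O
Why: Thiophile-promoted hydrolysis of an orthothioester, in which divalent mercury and BF3 ionise a C–S bond to a dithio-stabilised carbocation that water captures to give thioester 17, a second mercury-assisted hydrolysis gives acid 18, and the acidic medium completed by aqueous HF cleaves the primary silyl ether, all without base so that C5 keeps its configuration.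

**Step 9**
Reactants: 19 (R)-2-(13-hydroxytridecyl)-4-methyl-5-oxo-2,5-dihydrofuran-3-carboxylic acid
Product: 21 (R)-2-[13-(acetyloxy)tridecyl]-4-methyl-5-oxo-2,5-dihydrofuran-3-carboxylic acid, via mixed anhydride 20 (not isolated)
Conditions: Ac2O (excess), pyridine, CH2Cl2, 0 °C → rt; then H2O/THF, rt
Reagents that add atoms: acetic anhydride, CC(=O)OC(C)=O
Why: Pyridine-mediated O-acetylation (nucleophilic acyl substitution) of the primary alcohol with excess Ac2O, the carboxyl group being carried as mixed anhydride 20 that water cleaves again on work-up, while the weak base at room temperature does not deprotonate C5–H.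

**Compound list**

1 | 1,14-tetradecanediol | OCCCCCCCCCCCCCCO | starting material
2 | sodium 14-hydroxytetradecan-1-olate (monosodium alkoxide of 1) | [Na+].[O-]CCCCCCCCCCCCCCO | intermediate
3 | 14-[(tert-butyldimethylsilyl)oxy]tetradecan-1-ol | CC(C)(C)[Si](C)(C)OCCCCCCCCCCCCCCO | intermediate
4 | 14-[(tert-butyldimethylsilyl)oxy]tetradecanal | CC(C)(C)[Si](C)(C)OCCCCCCCCCCCCCC=O | intermediate
5 | methyl propiolate | C#CC(=O)OC | starting material
6 | methyl (R)-17-[(tert-butyldimethylsilyl)oxy]-4-hydroxyheptadec-2-ynoate | CC(C)(C)[Si](C)(C)OCCCCCCCCCCCCC[C@@H](O)C#CC(=O)OC | intermediate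
7 | methyl (2Z,4R)-17-[(tert-butyldimethylsilyl)oxy]-4-hydroxyheptadec-2-enoate | CC(C)(C)[Si](C)(C)OCCCCCCCCCCCCC[C@@H](O)/C=C\C(=O)OC | intermediate
8 | (R)-5-[13-(tert-butyldimethylsilyloxy)tridecyl]furan-2(5H)-one | CC(C)(C)[Si](C)(C)OCCCCCCCCCCCCC[C@H]1OC(=O)C=C1 | intermediate
9 | tris(methylthio)methane | CSC(SC)SC | starting material
10 | iodomethane | CI | starting material
11 | lithium (4S,5R)-5-[13-(tert-butyldimethylsilyloxy)tridecyl]-4-[tris(methylsulfanyl)methyl]-4,5-dihydrofuran-2-olate | CC(C)(C)[Si](C)(C)OCCCCCCCCCCCCC[C@H]1OC(O[Li])=C[C@@H]1C(SC)(SC)SC | intermediate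
12 | (3S,4S,5R)-5-[13-(tert-butyldimethylsilyloxy)tridecyl]-3-methyl-4-[tris(methylsulfanyl)methyl]oxolan-2-one (3,4-trans, 4,5-trans) | CC(C)(C)[Si](C)(C)OCCCCCCCCCCCCC[C@H]1OC(=O)[C@@H](C)[C@@H]1C(SC)(SC)SC | intermediate
13 | lithium (4S,5R)-5-[13-(tert-butyldimethylsilyloxy)tridecyl]-3-methyl-4-[tris(methylsulfanyl)methyl]-4,5-dihydrofuran-2-olate | CC(C)(C)[Si](C)(C)OCCCCCCCCCCCCC[C@H]1OC(O[Li])=C(C)[C@@H]1C(SC)(SC)SC | intermediate
14 | (3S,4S,5R)-5-[13-(tert-butyldimethylsilyloxy)tridecyl]-3-methyl-3-(phenylselanyl)-4-[tris(methylsulfanyl)methyl]oxolan-2-one (Se cis to C4–H) | CC(C)(C)[Si](C)(C)OCCCCCCCCCCCCC[C@H]1OC(=O)[C@@](C)([Se]c2ccccc2)[C@@H]1C(SC)(SC)SC | intermediate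
15 | (3S,4S,5R)-5-[13-(tert-butyldimethylsilyloxy)tridecyl]-3-methyl-3-(phenylseleninyl)-4-[tris(methylsulfanyl)methyl]oxolan-2-one (either configuration at selenium) | CC(C)(C)[Si](C)(C)OCCCCCCCCCCCCC[C@H]1OC(=O)[C@@](C)([Se](=O)c2ccccc2)[C@@H]1C(SC)(SC)SC | intermediate
16 | (R)-5-[13-(tert-butyldimethylsilyloxy)tridecyl]-3-methyl-4-[tris(methylsulfanyl)methyl]furan-2(5H)-one | CC(C)(C)[Si](C)(C)OCCCCCCCCCCCCC[C@H]1OC(=O)C(C)=C1C(SC)(SC)SC | intermediate
17 | S-methyl (R)-2-[13-(tert-butyldimethylsilyloxy)tridecyl]-4-methyl-5-oxo-2,5-dihydrofuran-3-carbothioate | CC(C)(C)[Si](C)(C)OCCCCCCCCCCCCC[C@H]1OC(=O)C(C)=C1C(=O)SC | intermediate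
18 | (R)-2-[13-(tert-butyldimethylsilyloxy)tridecyl]-4-methyl-5-oxo-2,5-dihydrofuran-3-carboxylic acid | CC(C)(C)[Si](C)(C)OCCCCCCCCCCCCC[C@H]1OC(=O)C(C)=C1C(=O)O | intermediate
19 | (R)-2-(13-hydroxytridecyl)-4-methyl-5-oxo-2,5-dihydrofuran-3-carboxylic acid | OCCCCCCCCCCCCC[C@H]1OC(=O)C(C)=C1C(=O)O | intermediate
20 | acetic (R)-2-[13-(acetyloxy)tridecyl]-4-methyl-5-oxo-2,5-dihydrofuran-3-carboxylic anhydride | CC(=O)OCCCCCCCCCCCCC[C@H]1OC(=O)C(C)=C1C(=O)OC(C)=O | intermediate
21 | (R)-2-[13-(acetyloxy)tridecyl]-4-methyl-5-oxo-2,5-dihydrofuran-3-carboxylic acid | CC(=O)OCCCCCCCCCCCCC[C@H]1OC(=O)C(C)=C1C(=O)O | target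

**Totals**

Total step count: 9. Longest linear sequence: 9 steps (1 → 21).

**Steps most likely to fail**

Step 7. The selenoxide may eliminate into the C3 methyl group instead of into the ring (certainly so if step 6 delivered selenium trans to C4–H), and sulfur may be oxidised alongside selenium. The fallback sets out from 14 and comes back at 19. The elimination is allowed to run toward the methyl group, giving (4S,5R)-5-[13-(tert-butyldimethylsilyloxy)tridecyl]-3-methylidene-4-[tris(methylsulfanyl)methyl]oxolan-2-one F1. Its orthothioester and silyl ether are cleaved as in step 8 (HgO, BF3·OEt2, THF/H2O; then aq. HF), the thiol being bound as its mercury thiolate as it forms, to give (2R,3S)-2-(13-hydroxytridecyl)-4-methylidene-5-oxooxolane-3-carboxylic acid F2. In F2 the ring C–H to be moved is α to the carboxyl group, and Et3N in CH2Cl2 at rt should shift the alkene into the ring (the base-mediated conjugation known for α-methylene paraconic acids), giving 19.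

Step 8. Ionisation of the vinylogous orthothioester may be slow, hydrolysis may stall at the thioester stage, and the primary hydroxyl set free in the acidic medium may be acylated by the activated thioester. The fallback sets out from 16 and comes back at 21, exchanging the protecting group before the acid is unmasked. Aqueous HF in MeCN gives (R)-5-(13-hydroxytridecyl)-3-methyl-4-[tris(methylsulfanyl)methyl]furan-2(5H)-one F3. Ac2O and pyridine give (R)-13-{4-methyl-5-oxo-3-[tris(methylsulfanyl)methyl]-2,5-dihydrofuran-2-yl}tridecyl acetate F4. Buffered unmasking with Hg(OCOCF3)2 and CaCO3 in MeCN/H2O at rt then releases 21 directly, with no free hydroxyl present and no strong acid to endanger the acetate.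

Step 5. Proton transfer from unreacted butenolide (γ-deprotonation at C5) to the carbanion or to enolate 11 may compete, methylation may be incomplete or occur twice, and excess carbanion consumes iodomethane. The fallback sets out from 8 and comes back at 12, separating the two bond formations. The conjugate addition is quenched with aq. NH4Cl at −78 °C and (4S,5R)-5-[13-(tert-butyldimethylsilyloxy)tridecyl]-4-[tris(methylsulfanyl)methyl]oxolan-2-one F5 is isolated. LiN(i-Pr)2 in THF at −78 °C then forms the enolate cleanly, and iodomethane methylates it anti to the C(SMe)3 group to give 12.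

**Further compounds**

F1 | step 7 | (4S,5R)-5-[13-(tert-butyldimethylsilyloxy)tridecyl]-3-methylidene-4-[tris(methylsulfanyl)methyl]oxolan-2-one | CC(C)(C)[Si](C)(C)OCCCCCCCCCCCCC[C@H]1OC(=O)C(=C)[C@@H]1C(SC)(SC)SC
F2 | step 7 | (2R,3S)-2-(13-hydroxytridecyl)-4-methylidene-5-oxooxolane-3-carboxylic acid | OCCCCCCCCCCCCC[C@H]1OC(=O)C(=C)[C@@H]1C(=O)O
F3 | step 8 | (R)-5-(13-hydroxytridecyl)-3-methyl-4-[tris(methylsulfanyl)methyl]furan-2(5H)-one | OCCCCCCCCCCCCC[C@H]1OC(=O)C(C)=C1C(SC)(SC)SC
F4 | step 8 | (R)-13-{4-methyl-5-oxo-3-[tris(methylsulfanyl)methyl]-2,5-dihydrofuran-2-yl}tridecyl acetate | CC(=O)OCCCCCCCCCCCCC[C@H]1OC(=O)C(C)=C1C(SC)(SC)SC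
F5 | step 5 | (4S,5R)-5-[13-(tert-butyldimethylsilyloxy)tridecyl]-4-[tris(methylsulfanyl)methyl]oxolan-2-one | CC(C)(C)[Si](C)(C)OCCCCCCCCCCCCC[C@H]1OC(=O)C[C@@H]1C(SC)(SC)SC
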